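**Retrosynthetic overview**
- Aryl–C(=O) bond: Houben–Hoesch acylation of phloroglucinol with a C20 hydroxy-tetraenenitrile, as the last step. The only ring is bought intact; no ring is formed in the route.
- Four Z-alkenes: one Lindlar semihydrogenation of a skipped C20 tetrayne.
- Tetrayne: C9–C10 sp–sp3 union (Cu/fluoride) of a C10–C20 bromodiynol with a C1–C9 silylated diyne nitrile.
- Halves: Cu-mediated alkyne–propargyl bromide couplings (C13–C14 and C6–C7) from small achiral pieces.
- C17 stereocenter and C16–C17 bond: new organocatalytic enantioselective propargylation of butanal with allenyltrimethylsilane.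

Assumption: allenyltrimethylsilane is taken as a catalogue reagent, and the catalyst antipode that gives Si-face attack in step 1 is fixed on the first run by Mosher-ester analysis of the alcohol.

**Step 1**
Reactants: 1 butanal; 2 allenyltrimethylsilane
Product: 4 (4R)-hept-1-yn-4-ol, via silyl ether 3 (not isolated)
Conditions: confined chiral BINOL-derived imidodiphosphorimidate (IDPi) acid (2 mol%), 2 (1.5 equiv), toluene, −60 °C, 48 h; then MeOH, cat. HCl, 0 °C
Reagents that add atoms: none
Why: Proposed new method: silylium-type asymmetric counteranion-directed propargylation, in which 2 silylates the IDPi, the N-silyl catalyst passes Me3Si+ to butanal, and the O-silyl oxocarbenium ion held in the confined chiral anion is attacked on its Si face by the CH2 terminus of the allenylsilane (anti-SE2'), after which the β-silyl-stabilised vinyl cation releases Me3Si+ to the next aldehyde to give alkyne 3 (C17 set as R) and close the cycle; the closest known reaction types are the IDPi-catalysed Hosomi–Sakurai allylation of aldehydes with allyltrimethylsilane and the racemic TiCl4-promoted allenylsilane propargylation.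

**Step 2**
Reactants: 4 (4R)-hept-1-yn-4-ol; 5 1,4-dibromobut-2-yne
Product: 6 (4R)-11-bromoundeca-6,9-diyn-4-ol
Conditions: 5 (4 equiv), CuI (1 equiv), K2CO3 (1.5 equiv), DMF, 0 °C → rt, Ar, dark
Reagents that add atoms: none
Why: Copper(I)-mediated sp–sp3 coupling of a terminal alkyne with a propargylic bromide (Jeffery-type skipped-diyne synthesis); excess 5 suppresses double coupling, K2CO3 does not deprotonate the secondary alcohol, the stereocenter is untouched, and CuI acts through the copper acetylide and is not consumed in the net equation.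

**Step 3**
Reactants: 7 hex-5-ynenitrile; 8 (3-bromoprop-1-yn-1-yl)trimethylsilane
Product: 9 9-(trimethylsilyl)nona-5,8-diynenitrile
Conditions: CuI (1 equiv), K2CO3 (1.5 equiv), DMF, rt, Ar
Reagents that add atoms: none
Why: Same copper-mediated alkyne–propargyl bromide coupling; the C-silyl group caps the new terminus so no oligomerisation occurs, and the nitrile is inert.

**Step 4**
Reactants: 6 (4R)-11-bromoundeca-6,9-diyn-4-ol; 9 9-(trimethylsilyl)nona-5,8-diynenitrile
Product: 10 (17R)-17-hydroxyicosa-5,8,11,14-tetraynenitrile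
Conditions: CuI (1 equiv), CsF (1.5 equiv), degassed DMF, rt, Ar, dark; short silica pad, used at once
Reagents that add atoms: none
Why: Fluoride-triggered desilylative copper coupling, in which CsF turns the alkynylsilane directly into the copper acetylide that displaces the propargylic bromide, so the base-sensitive terminal 1,4-diyne is never isolated and the C9–C10 bond joins the two halves.

**Step 5**
Reactants: 10 (17R)-17-hydroxyicosa-5,8,11,14-tetraynenitrile
Product: 11 (5Z,8Z,11Z,14Z,17R)-17-hydroxyicosa-5,8,11,14-tetraenenitrile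
Conditions: H2 (1 atm, stopped at 4.0 equiv uptake), Lindlar catalyst (Pd/CaCO3/Pb), quinoline, EtOAc, 10 °C
Reagents that add atoms: none
Why: Lindlar semihydrogenation delivers H2 syn to each of the four alkynes and so gives the four Z-alkenes; quinoline poisoning and volumetric control limit over-reduction, and the nitrile and alcohol are inert.

**Step 6**
Reactants: 11 (5Z,8Z,11Z,14Z,17R)-17-hydroxyicosa-5,8,11,14-tetraenenitrile; 12 phloroglucinol
Product: 14 (5Z,8Z,11Z,14Z,17R)-17-hydroxy-1-(2,4,6-trihydroxyphenyl)icosa-5,8,11,14-tetraen-1-one, via ketiminium chloride 13 (not isolated)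
Conditions: 12 (3 equiv), dry HCl (g), Et2O, 0 °C, 16 h; then H2O, 85 °C, 1 h (N2, BHT)
Reagents that add atoms: water, O
Why: Houben–Hoesch acylation, in which phloroglucinol attacks the HCl-activated nitrile at carbon to give ketiminium salt 13, which resists a second acylation and hydrolyses to the ketone in warm water; no Lewis acid is needed with this arene, and HCl in ether at 0 °C does not add to isolated 1,2-dialkyl Z-alkenes or substitute the secondary alcohol.

**Compound list**
1 | butanal | CCCC=O | starting material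
2 | allenyltrimethylsilane [trimethyl(propa-1,2-dien-1-yl)silane] | C=C=C[Si](C)(C)C | starting material
3 | trimethyl{[(4R)-hept-1-yn-4-yl]oxy}silane | CCC[C@@H](O[Si](C)(C)C)CC#C | intermediate
4 | (4R)-hept-1-yn-4-ol | CCC[C@@H](O)CC#C | intermediate
5 | 1,4-dibromobut-2-yne | BrCC#CCBr | starting material
6 | (4R)-11-bromoundeca-6,9-diyn-4-ol | CCC[C@@H](O)CC#CCC#CCBr | intermediate
7 | hex-5-ynenitrile | C#CCCCC#N | starting material
8 | (3-bromoprop-1-yn-1-yl)trimethylsilane | C[Si](C)(C)C#CCBr | starting material
9 | 9-(trimethylsilyl)nona-5,8-diynenitrile | C[Si](C)(C)C#CCC#CCCCC#N | intermediate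
10 | (17R)-17-hydroxyicosa-5,8,11,14-tetraynenitrile | CCC[C@@H](O)CC#CCC#CCC#CCC#CCCCC#N | intermediate
11 | (5Z,8Z,11Z,14Z,17R)-17-hydroxyicosa-5,8,11,14-tetraenenitrile | CCC[C@@H](O)C/C=C\C/C=C\C/C=C\C/C=C\CCCC#N | intermediate
12 | phloroglucinol (benzene-1,3,5-triol) | Oc1cc(O)cc(O)c1 | starting material
13 | (5Z,8Z,11Z,14Z,17R)-17-hydroxy-1-(2,4,6-trihydroxyphenyl)icosa-5,8,11,14-tetraen-1-iminium chloride | CCC[C@@H](O)C/C=C\C/C=C\C/C=C\C/C=C\CCCC(=[NH2+])c1c(O)cc(O)cc1O.[Cl-] | intermediate
14 | (5Z,8Z,11Z,14Z,17R)-17-hydroxy-1-(2,4,6-trihydroxyphenyl)icosa-5,8,11,14-tetraen-1-one | CCC[C@@H](O)C/C=C\C/C=C\C/C=C\C/C=C\CCCC(=O)c1c(O)cc(O)cc1O | target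

**Step count**
Total steps: 6. Longest linear sequence: 5 (steps 1, 2, 4, 5, 6).

**Steps most likely to fail**

Step 1 (the new reaction). Allenyltrimethylsilane is a weaker π-nucleophile than allyltrimethylsilane, butanal can self-condense under silylium catalysis, a [3+2] annulation to a silyl dihydrofuran can compete, and the level and sense of induction are untested. The fallback is known chemistry and changes nucleophile and mechanism. It sets out from 1 and returns at 4. Chiral-phosphoric-acid-catalysed propargylboration of 1 with commercial allenylboronic acid pinacol ester ((S)-TRIP 5 mol%, 4 Å MS, toluene, −20 °C) runs through a closed six-membered transition state with the acid hydrogen-bonded to the boronate. It gives 2-{[(4R)-hept-1-yn-4-yl]oxy}-4,4,5,5-tetramethyl-1,3,2-dioxaborolane F1, which aqueous work-up hydrolyses to 4. The enantiomeric excess for an unbranched aldehyde is expected to be only moderate.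

Step 5. Fourfold semihydrogenation can stall or over-reduce, and the by-products are hard to separate (AgNO3–silica). The fallback sets out from 10 and returns at 11 and replaces catalytic hydrogenation by stoichiometric syn-hydroboration and protonolysis. Dicyclohexylborane (5.2 equiv, THF, 0 °C; one equivalent is taken up by the hydroxyl group) gives (5Z,8Z,11Z,14Z,17R)-5,8,11,14-tetrakis(dicyclohexylboranyl)-17-[(dicyclohexylboranyl)oxy]icosa-5,8,11,14-tetraenenitrile F2 (boron regioisomers at each alkene, one drawn). Acetic acid (rt → 45 °C) then replaces every C–B and O–B bond by C–H and O–H with retention, giving 11; over-reduction cannot occur.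

Step 6. The free 17-OH can enter a Pinner reaction with the activated nitrile, the polyene sees HCl and a hot aqueous hydrolysis, and the lipophilic ketiminium salt may hydrolyse slowly. The fallback sets out from 7 and 12 and returns at 14; it installs the aryl ketone before any polyene exists and carries it protected.
- Hoesch reaction of 12 with 7 (HCl gas, Et2O, 0 °C) gives 1-(2,4,6-trihydroxyphenyl)hex-5-yn-1-iminium chloride F3, which is boiled in water to 1-(2,4,6-trihydroxyphenyl)hex-5-yn-1-one F4.
- NaH and chloromethyl methyl ether (DMF, 0 °C) give 1-[2,4,6-tris(methoxymethoxy)phenyl]hex-5-yn-1-one F5.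
- Coupling with 8 as in step 3 gives 1-[2,4,6-tris(methoxymethoxy)phenyl]-9-(trimethylsilyl)nona-5,8-diyn-1-one F6.
- CuI/CsF union with 6 as in step 4 gives (17R)-17-hydroxy-1-[2,4,6-tris(methoxymethoxy)phenyl]icosa-5,8,11,14-tetrayn-1-one F7.
- Lindlar reduction as in step 5 gives (5Z,8Z,11Z,14Z,17R)-17-hydroxy-1-[2,4,6-tris(methoxymethoxy)phenyl]icosa-5,8,11,14-tetraen-1-one F8.
- HCl in MeOH (rt → 40 °C) removes the three MOM groups to give 14.

**Further compounds**
F1 | step 1 | 2-{[(4R)-hept-1-yn-4-yl]oxy}-4,4,5,5-tetramethyl-1,3,2-dioxaborolane | CCC[C@@H](OB1OC(C)(C)C(C)(C)O1)CC#C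
F2 | step 5 | (5Z,8Z,11Z,14Z,17R)-5,8,11,14-tetrakis(dicyclohexylboranyl)-17-[(dicyclohexylboranyl)oxy]icosa-5,8,11,14-tetraenenitrile | N#CCCC/C(B(C1CCCCC1)C1CCCCC1)=C\C/C(B(C1CCCCC1)C1CCCCC1)=C\C/C(B(C1CCCCC1)C1CCCCC1)=C\C/C(B(C1CCCCC1)C1CCCCC1)=C\C[C@@H](CCC)OB(C1CCCCC1)C1CCCCC1
F3 | step 6 | 1-(2,4,6-trihydroxyphenyl)hex-5-yn-1-iminium chloride | C#CCCCC(=[NH2+])c1c(O)cc(O)cc1O.[Cl-]
F4 | step 6 | 1-(2,4,6-trihydroxyphenyl)hex-5-yn-1-one | C#CCCCC(=O)c1c(O)cc(O)cc1O
F5 | step 6 | 1-[2,4,6-tris(methoxymethoxy)phenyl]hex-5-yn-1-one | C#CCCCC(=O)c1c(OCOC)cc(OCOC)cc1OCOC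
F6 | step 6 | 1-[2,4,6-tris(methoxymethoxy)phenyl]-9-(trimethylsilyl)nona-5,8-diyn-1-one | C[Si](C)(C)C#CCC#CCCCC(=O)c1c(OCOC)cc(OCOC)cc1OCOC
F7 | step 6 | (17R)-17-hydroxy-1-[2,4,6-tris(methoxymethoxy)phenyl]icosa-5,8,11,14-tetrayn-1-one | CCC[C@@H](O)CC#CCC#CCC#CCC#CCCCC(=O)c1c(OCOC)cc(OCOC)cc1OCOC
F8 | step 6 | (5Z,8Z,11Z,14Z,17R)-17-hydroxy-1-[2,4,6-tris(methoxymethoxy)phenyl]icosa-5,8,11,14-tetraen-1-one | CCC[C@@H](O)C/C=C\C/C=C\C/C=C\C/C=C\CCCC(=O)c1c(OCOC)cc(OCOC)cc1OCOC
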